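## The problem

The target, 4-[(2,4-dihydroxy-6-methylbenzoyl)oxy]-2-heptyl-6-hydroxybenzoic acid, is a depside. Ring A (an orsellinoyl unit) is joined through an aryl ester to the C4 oxygen of ring B, a 2-heptyl-4,6-dioxygenated benzoic acid. There is no stereocentre, so the task is one of regiochemistry and of the timing of functional groups. Ring B carries carboxyl (C1), heptyl (C2) and hydroxyl (C6) on three adjacent carbons, and its two oxygens must be told apart: O4 acylated, O6 free. The depside ester is cleaved by hydroxide, alkoxides and amines, and both rings are β-resorcylic acid derivatives that decarboxylate when heated or held in strong acid as free acids. The ring B carboxyl must therefore be released without base, and the phenols unmasked late. The enabling feature is that B C2 (heptyl), C3, C4 (oxygen) and C5 match C6, C5, C4 and C3 of a 6-heptyl-4-hydroxy-2-pyrone, whose acidic 4-hydroxyl can be acylated by ring A before ring B exists. The remaining B C1 (carboxyl) and B C6 (hydroxyl) have the oxidation level of an alkyne bearing an ester and an oxygen substituent, so a (4+2) cycloaddition across pyrone C3 and C6, followed by loss of the lactone bridge, would close ring B directly as an arene.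

## Retrosynthesis

**19 back to 18 and 17 (unmasking).** Cutting the O–CH3 bond at B C6 leads from target 19 to methyl ether 18, and cutting three O–CH2Ph bonds (the ring B ester and the two ring A ethers) leads from 18 to the fully protected depside 17. Benzyl is used wherever hydrogenolysis can do the unmasking, because basic or nucleophilic ester cleavage would break the depside link. The one methyl ether comes with the alkyne partner; it sits next to the carboxyl, which can direct its removal by a boron Lewis acid through a six-membered chelate. Hydrogenolysis is placed first so that the Lewis acid meets a single ether and a defined intermediate 18, not a mixture of partly debenzylated compounds. Both forward reactions must spare the aryl ester and must not decarboxylate the product.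

**17 back to 9 and 15 (key cut).** Ring B of 17 is cut at C1–C2 and C5–C6, with the lactone bridge restored, giving 4-aroyloxy-2-pyrone 9 and alkoxypropiolate 15. The neighbouring cut at the depside C–O bond would only postpone the construction of a tetrasubstituted ring B. This cut builds the ring, places all four substituents, and keeps the ester link to ring A in place. Precursor 9 has no aromatic substitution problem on the B side and 15 is a three-carbon fragment. The forward reaction must put the ester beside heptyl, must tolerate the aroyl ester at the required temperature, and must aromatise without an oxidant; the decarboxylative cycloreversion of bridged lactone 16 provides the last.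

**9 back to 8 and 4.** The ester C–O bond of 9 is cut to give hydroxypyrone 8 and acid chloride 4. The 4-hydroxyl of 8 is a vinylogous carboxylic acid and the only hydroxyl present, so the later problem of choosing between two ring B oxygens does not arise. The forward acylation must occur on oxygen and not at C3.

**8 back to 5 and 6.** The bond between the first and second carbons of the heptyl chain is cut, giving commercial triketide lactone 5 and bromide 6. Building the pyrone from an acyclic 3,5-dioxo ester would take more steps, whereas 5 already holds the ring and every oxygen. The forward step needs a dianion of 5 that alkylates only at the methyl carbon.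

**4 back to 3, 2 and 1.** Acid chloride 4 is traced through acid 3 and tribenzyl compound 2 to commercial orsellinic acid 1, which contains all of ring A. Both phenols must be masked so that they do not compete in the acylation of 8, and benzyl is set by the endgame. The forward sequence is perbenzylation, hydrolysis of a hindered benzoate, and chloride formation.

**15 back to 12 and 13, and 12 back to 10.** The bond between the alkyne and the carboxyl carbon of 15 is cut, giving methoxyethyne 12 and chloroformate 13; 12 comes from chloroacetal 10 by twofold base-induced elimination. A methyl ynol ether is preferred to an ethyl or tert-butyl one because it has no β-hydrogen and cannot fragment thermally to a ketene at the cycloaddition temperature. A benzyl ynol ether would be open to sigmatropic rearrangement. The forward steps must handle a volatile alkyne and must avoid a second attack on the product.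

## Roads not taken

**Alternative 1:** Ring B would be cut at C1–C6 and C2–C3 into 1-methoxy-1,3-bis(trimethylsilyloxy)buta-1,3-diene A1 and benzyl dec-2-ynoate A2. In the forward direction a (4+2) cycloaddition, with the nucleophilic diene terminus adding to the heptyl-bearing β-carbon of A2, then loss of the alkoxy and silyl groups, would give benzyl 2-heptyl-4,6-dihydroxybenzoate A3.
- Merits: A3 has both hydroxyls free and already differentiated by hydrogen bonding of O6 to the ester. Acylation at O4 with acid chloride 4 and one hydrogenolysis would finish the synthesis with no ether cleavage, about two steps shorter than the chosen route, and the diene type is better documented.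
- Weak points: a β-alkyl ynoate is a sluggish partner for this diene; A1 is sensitive to heat and moisture; conjugate addition followed by closure through oxygen can divert material to pyranones; and the depside bond is made late.
- Comparison: in step count and precedent this road is at least as good as the chosen one. The chosen plan sets against it a three-fragment convergence in which ring B closes on the preformed depside, an irreversible aromatisation under neutral conditions, and a fallback that runs through the same resorcylate A3 made by classical chemistry.

**Alternative 2:** No ring bond would be cut; the C2–heptyl and C1–carboxyl bonds are disconnected. Forward, halogen–magnesium exchange on 1,2-dibromo-3,5-dimethoxybenzene A4 would release 3,5-dimethoxybenzyne A5. Heptylmagnesium bromide A6 would add at the aryne carbon remote from the flanking methoxy group, and carboxylation of the resulting aryl-magnesium species would give 2-heptyl-4,6-dimethoxybenzoic acid A7.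
- Merits: nucleophile addition to 3-alkoxyarynes is regiochemically dependable, two substituents are set in one flask, and every reaction type is known.
- Weak points: the step closes no ring; exchange and protonation compete with addition; and A7 then needs cleavage of two methyl ethers, one of them not chelated, under forcing Lewis-acid conditions that invite decarboxylation, followed by benzyl ester formation, selective acylation with 4 and hydrogenolysis.
- Comparison: the precedent is better than for the chosen key step and the overall length is similar. The chosen plan sets against it a single ether cleavage placed where chelation makes it mild, and no stage at which a free β-resorcylic acid meets hot or strongly acidic conditions.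

**Alternative 3:** Ring A, not ring B, would be disconnected, at A C5–C6, A C2–C3, A C4–C5 and A C1–C2. Forward, irradiation of diazo ketone A8, benzyl 2-(benzyloxy)-4-{[(2E)-5-diazo-3-methyl-4-oxopent-2-enoyl]oxy}-6-heptylbenzoate, would trigger a Wolff rearrangement to a vinylketene. tert-Butoxyethyne A9 would intercept it by (2+2) cycloaddition, and four-electron ring opening and six-electron ring closure would give benzyl 2-(benzyloxy)-4-{[4-(tert-butoxy)-2-hydroxy-6-methylbenzoyl]oxy}-6-heptylbenzoate A10.
- Merits: the regiochemistry of this benzannulation with ynol ethers is well established, better than that of the chosen key step; ring A emerges with O2 free and O4 masked; and the ester link is already present.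
- Weak points: the ring-forming step is spent on ring A, which can be bought complete as orsellinic acid 1, while ring B must still be made beforehand as a selectively protected phenol. A8 combines a diazo group with an electron-poor alkene and a photoactive aryl ester, and the end needs both acid and hydrogenolysis.
- Comparison: it has the safer key step but is clearly longer. The chosen plan applies its ring construction to ring B, where the difficulty lies.

Key step: step 8

Remark: ring A is the orsellinoyl ring (C1 acyl carbon, C2 and C4 oxygens, C6 methyl) and ring B the heptyl-bearing benzoic acid ring (C1 carboxyl, C2 heptyl, C4 ester oxygen, C6 hydroxyl); the target is achiral, and the transient bridged lactone 16 is racemic.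

## Route

Step 1
Reactants: 1 orsellinic acid
Product: 2 benzyl 2,4-bis(benzyloxy)-6-methylbenzoate
Conditions: BnBr (3.5 equiv), K2CO3, DMF, rt to 60 °C
Reagents that add atoms: benzyl bromide, BrCc1ccccc1
Why: Williamson-type O-alkylation of the carboxylate and both phenoxides; the carboxylate reacts first, which blocks decarboxylation, and warming completes benzylation of the hydrogen-bonded 2-hydroxyl.

Step 2
Reactants: 2 benzyl 2,4-bis(benzyloxy)-6-methylbenzoate
Product: 3 2,4-bis(benzyloxy)-6-methylbenzoic acid
Conditions: KOH, DMSO/H2O, 90 °C; then aq. HCl
Reagents that add atoms: potassium hydroxide, [K+].[OH-]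
Why: Saponification of a doubly ortho-substituted benzoate needs the poorly solvated hydroxide of aqueous DMSO; aryl benzyl ethers are inert to base, so only the ester is cleaved.

Step 3
Reactants: 3 2,4-bis(benzyloxy)-6-methylbenzoic acid
Product: 4 2,4-bis(benzyloxy)-6-methylbenzoyl chloride
Conditions: (COCl)2, DMF (cat.), CH2Cl2, 0 °C to rt; concentrate
Reagents that add atoms: oxalyl chloride, ClC(=O)C(=O)Cl
Why: Acid chloride formation through the Vilsmeier-type chloroiminium species is fast at low temperature and leaves the benzyl ethers alone; the crude chloride is used at once.

Step 4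
Reactants: 5 4-hydroxy-6-methyl-2H-pyran-2-one; 6 1-bromohexane
Product: 8 6-heptyl-4-hydroxy-2H-pyran-2-one, via dilithiated pyrone 7 (not isolated)
Conditions: LiN(iPr)2 (2.4 equiv), THF/DMPU, −78 °C; then 6, −78 °C to rt; aq. HCl
Reagents that add atoms: none
Why: Dianion alkylation: the first equivalent of base forms the 4-oxide and the second removes a proton from the 6-methyl group, and this more basic carbanion attacks the primary bromide (SN2), lengthening methyl to heptyl.

Step 5
Reactants: 4 2,4-bis(benzyloxy)-6-methylbenzoyl chloride; 8 6-heptyl-4-hydroxy-2H-pyran-2-one
Product: 9 6-heptyl-2-oxo-2H-pyran-4-yl 2,4-bis(benzyloxy)-6-methylbenzoate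
Conditions: Et3N, CH2Cl2, 0 °C to rt
Reagents that add atoms: none
Why: O-acylation of the acidic 4-hydroxyl (a vinylogous carboxylic acid) by an aroyl chloride under amine base gives the 4-aroyloxy-2-pyrone; the absence of a nucleophilic catalyst and the two ortho substituents of the aroyl group disfavour acyl migration from oxygen to C3.

Step 6
Reactants: 10 2-chloro-1,1-dimethoxyethane
Product: 12 methoxyethyne, via sodium methoxyacetylide 11 (not isolated)
Conditions: NaNH2 (3 equiv), liq. NH3, −33 °C; evaporate NH3; aq. NaCl, −70 °C; distil into THF at −78 °C
Reagents that add atoms: none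
Why: Twofold elimination (loss of methanol, then of HCl) by NaNH2 and deprotonation give the sodium acetylide, which water protonates; this is the classical alkoxyacetylene preparation, and the low-boiling, hazardous alkyne is kept cold and dilute in THF.

Step 7
Reactants: 12 methoxyethyne; 13 benzyl chloroformate
Product: 15 benzyl 3-methoxyprop-2-ynoate, via lithium methoxyacetylide 14 (not isolated)
Conditions: n-BuLi, THF, −78 °C; add to 13 in THF, −78 to −20 °C; pH 7 buffer
Reagents that add atoms: none
Why: Deprotonation of the terminal alkyne and acylation of the lithium acetylide by the chloroformate (inverse addition, low temperature) give the donor–acceptor ynoate, as is known for ethoxyacetylene with ethyl chloroformate; a neutral work-up avoids hydration of the triple bond.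

Step 8
Reactants: 9 6-heptyl-2-oxo-2H-pyran-4-yl 2,4-bis(benzyloxy)-6-methylbenzoate; 15 benzyl 3-methoxyprop-2-ynoate
Product: 17 benzyl 4-{[2,4-bis(benzyloxy)-6-methylbenzoyl]oxy}-2-heptyl-6-methoxybenzoate, via bridged lactone 16 (not isolated)
Conditions: 15 (3 equiv), PhMe, BHT (cat.), sealed tube, 160 °C
Reagents that add atoms: none
Why: Proposed new method: the pyrone diene (C3 to C6) and the alkyne should combine in an asynchronous (4+2) cycloaddition, the ester-bearing alkyne carbon (the nucleophilic β-carbon of the ynol ether) bonding to pyrone C6 and the methoxy-bearing carbon (the electrophilic β-carbon of the ynoate) to pyrone C3, to give bridged lactone 16. Lactone 16 then loses CO2 by retro-(4+2) cleavage, which is irreversible and delivers the arene directly, so no oxidation or elimination step is needed. The closest known reaction type is the Diels–Alder/decarboxylation sequence of 2-pyrones with alkynoates or ynamines; a donor–acceptor 3-alkoxypropiolate has not been shown as the partner. Ring B is closed by this intermolecular cycloaddition, which forms both new bonds (B C1–C2 and B C5–C6), and the lactone-bridged ring of 16 is only transient. The two bridgehead stereocentres of 16 form as a racemate and vanish on aromatisation, so 17 has no stereocentre. The selectivity required is regiochemical and is secured by matched polarisation: C6 is the electrophilic and C3 the nucleophilic terminus of the pyrone diene, so either frontier-orbital pairing gives the same orientation, with the ester beside heptyl and the methoxy group at B C6. The hindered 2,6-disubstituted aroyl ester should resist acyl transfer at this temperature, and the methyl ynol ether, having no β-hydrogen, cannot fragment to a ketene.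

Step 9
Reactants: 17 benzyl 4-{[2,4-bis(benzyloxy)-6-methylbenzoyl]oxy}-2-heptyl-6-methoxybenzoate
Product: 18 4-[(2,4-dihydroxy-6-methylbenzoyl)oxy]-2-heptyl-6-methoxybenzoic acid
Conditions: H2 (1 atm), Pd/C, EtOAc, rt
Reagents that add atoms: none
Why: Hydrogenolysis over Pd/C cleaves the benzyl ester and both benzyl ethers; the aryl ester of the depside and the methyl ether are not benzylic C–O bonds and persist.

Step 10
Reactants: 18 4-[(2,4-dihydroxy-6-methylbenzoyl)oxy]-2-heptyl-6-methoxybenzoic acid
Product: 19 4-[(2,4-dihydroxy-6-methylbenzoyl)oxy]-2-heptyl-6-hydroxybenzoic acid
Conditions: BCl3 (6 equiv), CH2Cl2, −78 to 0 °C; then H2O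
Reagents that add atoms: none
Why: Chelation-directed ether cleavage: BCl3 forms an acyloxyborane with the carboxyl that binds the adjacent methoxy oxygen in a six-membered chelate, and chloride removes the methyl group by SN2. The excess reagent covers the two free phenols, and the aryl ester should survive at low temperature.

## Compound list

1 | orsellinic acid (2,4-dihydroxy-6-methylbenzoic acid) | Cc1cc(O)cc(O)c1C(=O)O | starting material
2 | benzyl 2,4-bis(benzyloxy)-6-methylbenzoate | Cc1cc(OCc2ccccc2)cc(OCc2ccccc2)c1C(=O)OCc1ccccc1 | intermediate
3 | 2,4-bis(benzyloxy)-6-methylbenzoic acid | Cc1cc(OCc2ccccc2)cc(OCc2ccccc2)c1C(=O)O | intermediate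
4 | 2,4-bis(benzyloxy)-6-methylbenzoyl chloride | Cc1cc(OCc2ccccc2)cc(OCc2ccccc2)c1C(=O)Cl | intermediate
5 | 4-hydroxy-6-methyl-2H-pyran-2-one | CC1=CC(O)=CC(=O)O1 | starting material
6 | 1-bromohexane | CCCCCCBr | starting material
7 | dilithium salt of the O4,C7-dianion of 4-hydroxy-6-methyl-2H-pyran-2-one | [Li+].[Li+].[CH2-]C1=CC([O-])=CC(=O)O1 | intermediate
8 | 6-heptyl-4-hydroxy-2H-pyran-2-one | CCCCCCCC1=CC(O)=CC(=O)O1 | intermediate
9 | 6-heptyl-2-oxo-2H-pyran-4-yl 2,4-bis(benzyloxy)-6-methylbenzoate | CCCCCCCC1=CC(OC(=O)c2c(C)cc(OCc3ccccc3)cc2OCc2ccccc2)=CC(=O)O1 | intermediate
10 | 2-chloro-1,1-dimethoxyethane (chloroacetaldehyde dimethyl acetal) | COC(CCl)OC | starting material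
11 | sodium methoxyacetylide | [Na+].[C-]#COC | intermediate
12 | methoxyethyne (methoxyacetylene) | COC#C | intermediate
13 | benzyl chloroformate | O=C(Cl)OCc1ccccc1 | starting material
14 | lithium methoxyacetylide | [Li+].[C-]#COC | intermediate
15 | benzyl 3-methoxyprop-2-ynoate | COC#CC(=O)OCc1ccccc1 | intermediate
16 | benzyl 8-{[2,4-bis(benzyloxy)-6-methylbenzoyl]oxy}-1-heptyl-5-methoxy-3-oxo-2-oxabicyclo[2.2.2]octa-5,7-diene-6-carboxylate (racemic) | CCCCCCCC12OC(=O)C(C(OC)=C1C(=O)OCc1ccccc1)C(OC(=O)c1c(C)cc(OCc3ccccc3)cc1OCc1ccccc1)=C2 | intermediate
17 | benzyl 4-{[2,4-bis(benzyloxy)-6-methylbenzoyl]oxy}-2-heptyl-6-methoxybenzoate | CCCCCCCc1cc(OC(=O)c2c(C)cc(OCc3ccccc3)cc2OCc2ccccc2)cc(OC)c1C(=O)OCc1ccccc1 | intermediate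
18 | 4-[(2,4-dihydroxy-6-methylbenzoyl)oxy]-2-heptyl-6-methoxybenzoic acid | CCCCCCCc1cc(OC(=O)c2c(C)cc(O)cc2O)cc(OC)c1C(=O)O | intermediate
19 | 4-[(2,4-dihydroxy-6-methylbenzoyl)oxy]-2-heptyl-6-hydroxybenzoic acid | CCCCCCCc1cc(OC(=O)c2c(C)cc(O)cc2O)cc(O)c1C(=O)O | target

## Step count and risks

Total steps: 10. Longest linear sequence: 7 steps (steps 1, 2, 3, 5, 8, 9, 10).

**Step 8 (key step, Proposed new method).** The most likely failure is that the cycloaddition is too slow. Both partners are electronically damped: donor and acceptor on the alkyne partly cancel, and the pyrone carries an oxygen donor at C4. One new bond must also form at the hindered heptyl-bearing C6, so thermal oligomerisation of 15 or acyl scrambling of 9 may consume material first. Incomplete regiocontrol is the second possibility. High pressure at moderate temperature is the remedy at the level of conditions. The fallback uses known chemistry only, sets out from acid chloride 4 and rejoins the route at target 19. Commercial 5-heptylbenzene-1,3-diol F1 is carboxylated ortho to one hydroxyl with MeOMgOCO2Me in DMF at 120 °C (a Kolbe–Schmitt-type carboxylation, standard for 5-alkylresorcinols) to give 2-heptyl-4,6-dihydroxybenzoic acid F2. The carboxylate alone is benzylated (BnBr, KHCO3, DMF, rt) to benzyl 2-heptyl-4,6-dihydroxybenzoate F3. The non-chelated 4-hydroxyl of F3 is acylated by 4 (Et3N, CH2Cl2, 0 °C) to benzyl 4-{[2,4-bis(benzyloxy)-6-methylbenzoyl]oxy}-2-heptyl-6-hydroxybenzoate F4. Hydrogenolysis of the three benzyl groups (H2, Pd/C, EtOAc) then gives 19 directly, with no ether cleavage.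

**Step 5.** The most likely failure is acylation at C3 or migration of the acyl group from oxygen to C3, or acylation so slow with the hindered aroyl chloride and the weakly nucleophilic pyrone oxide that hydrolysis wins. The fallback sets out from 8 and rejoins at 17 by attaching ring A after ring B is built. 8 is acetylated (Ac2O, pyridine) to 6-heptyl-2-oxo-2H-pyran-4-yl acetate F5. F5 and 15 are heated as in step 8 to give, through benzyl 8-(acetyloxy)-1-heptyl-5-methoxy-3-oxo-2-oxabicyclo[2.2.2]octa-5,7-diene-6-carboxylate F6, benzyl 4-(acetyloxy)-2-heptyl-6-methoxybenzoate F7. The aryl acetate is removed (K2CO3, MeOH, 0 °C) without touching the hindered benzyl ester, giving benzyl 2-heptyl-4-hydroxy-6-methoxybenzoate F8. F8 is acylated by 4 (Et3N, DMAP, CH2Cl2), an ordinary phenol esterification, to give 17.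

**Step 7.** The most likely failure is loss of the low-boiling alkyne before lithiation, or over-reaction: a second acetylide attacking the ester of the product, or nucleophiles and water adding to its electron-poor triple bond during quench and purification. The fallback sets out from 12 and rejoins at 15. Lithium acetylide 14, generated as before, is carboxylated with CO2 gas at −78 °C to lithium 3-methoxyprop-2-ynoate F9, a carboxylate that cannot be attacked a second time. After solvent exchange to DMF, O-alkylation with benzyl bromide at rt gives 15.

**Step 10.** The most likely failure is cleavage of the depside ester once the ring A 2-hydroxyl is borylated and activates the adjacent carbonyl. Incomplete demethylation (the polyhydroxy acid dissolves poorly in CH2Cl2) and decarboxylation of the product during acidic work-up are the other risks. The fallback sets out from 17 and rejoins at 19 by reversing the order of the two deprotections. 17 is treated with BCl3 (CH2Cl2, −78 to −20 °C) while still fully lipophilic. The two chelated ethers, the methyl ether at B C6 and the benzyl ether at A C2, are cleaved to give benzyl 4-{[4-(benzyloxy)-2-hydroxy-6-methylbenzoyl]oxy}-2-heptyl-6-hydroxybenzoate F10. Hydrogenolysis (H2, Pd/C, EtOAc) of the remaining benzyl ester and ether gives 19, and any further benzyl loss in the first stage converges on the same product.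

## Further compounds

F1 | step 8 | 5-heptylbenzene-1,3-diol | CCCCCCCc1cc(O)cc(O)c1
F2 | step 8 | 2-heptyl-4,6-dihydroxybenzoic acid | CCCCCCCc1cc(O)cc(O)c1C(=O)O
F3 | step 8 | benzyl 2-heptyl-4,6-dihydroxybenzoate | CCCCCCCc1cc(O)cc(O)c1C(=O)OCc1ccccc1
F4 | step 8 | benzyl 4-{[2,4-bis(benzyloxy)-6-methylbenzoyl]oxy}-2-heptyl-6-hydroxybenzoate | CCCCCCCc1cc(OC(=O)c2c(C)cc(OCc3ccccc3)cc2OCc2ccccc2)cc(O)c1C(=O)OCc1ccccc1
F5 | step 5 | 6-heptyl-2-oxo-2H-pyran-4-yl acetate | CCCCCCCC1=CC(OC(C)=O)=CC(=O)O1
F6 | step 5 | benzyl 8-(acetyloxy)-1-heptyl-5-methoxy-3-oxo-2-oxabicyclo[2.2.2]octa-5,7-diene-6-carboxylate | CCCCCCCC12OC(=O)C(C(OC)=C1C(=O)OCc1ccccc1)C(OC(C)=O)=C2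
F7 | step 5 | benzyl 4-(acetyloxy)-2-heptyl-6-methoxybenzoate | CCCCCCCc1cc(OC(C)=O)cc(OC)c1C(=O)OCc1ccccc1
F8 | step 5 | benzyl 2-heptyl-4-hydroxy-6-methoxybenzoate | CCCCCCCc1cc(O)cc(OC)c1C(=O)OCc1ccccc1
F9 | step 7 | lithium 3-methoxyprop-2-ynoate | [Li+].COC#CC([O-])=O
F10 | step 10 | benzyl 4-{[4-(benzyloxy)-2-hydroxy-6-methylbenzoyl]oxy}-2-heptyl-6-hydroxybenzoate | CCCCCCCc1cc(OC(=O)c2c(C)cc(OCc3ccccc3)cc2O)cc(O)c1C(=O)OCc1ccccc1
A1 | alternative 1 | 1-methoxy-1,3-bis(trimethylsilyloxy)buta-1,3-diene | COC(O[Si](C)(C)C)=CC(=C)O[Si](C)(C)C
A2 | alternative 1 | benzyl dec-2-ynoate | CCCCCCCC#CC(=O)OCc1ccccc1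
A3 | alternative 1 | benzyl 2-heptyl-4,6-dihydroxybenzoate | CCCCCCCc1cc(O)cc(O)c1C(=O)OCc1ccccc1
A4 | alternative 2 | 1,2-dibromo-3,5-dimethoxybenzene | COc1cc(OC)c(Br)c(Br)c1
A5 | alternative 2 | 3,5-dimethoxybenzyne | COC1=CC(OC)=CC#C1
A6 | alternative 2 | heptylmagnesium bromide | CCCCCCC[Mg]Br
A7 | alternative 2 | 2-heptyl-4,6-dimethoxybenzoic acid | CCCCCCCc1cc(OC)cc(OC)c1C(=O)O
A8 | alternative 3 | benzyl 2-(benzyloxy)-4-{[(2E)-5-diazo-3-methyl-4-oxopent-2-enoyl]oxy}-6-heptylbenzoate | CCCCCCCc1cc(OC(=O)/C=C(\C)C(=O)C=[N+]=[N-])cc(OCc2ccccc2)c1C(=O)OCc1ccccc1
A9 | alternative 3 | tert-butoxyethyne | CC(C)(C)OC#C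
A10 | alternative 3 | benzyl 2-(benzyloxy)-4-{[4-(tert-butoxy)-2-hydroxy-6-methylbenzoyl]oxy}-6-heptylbenzoate | CCCCCCCc1cc(OC(=O)c2c(C)cc(OC(C)(C)C)cc2O)cc(OCc2ccccc2)c1C(=O)OCc1ccccc1
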